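**Strategy.** The carbocyclic enone ring (C4a–C5–C6–C7–C8–C8a, chromenone numbering) is disconnected across C7–C8 and C5–C6. This removes C6–C7 as a two-carbon acrylate unit and leaves an intact dihydropyran, methyl (2S,4R)-2-heptadecyl-4-hydroxy-6-methyl-3,4-dihydro-2H-pyran-5-carboxylate. The key step exploits the C4a=C8a enol-ether double bond of the pyran ring, which makes the C8 methyl vinylogously acidic towards the C5 ester. The lithium dienolate adds through C8 to allyl acrylate (C7), and the new C6 enolate acylates C5 (Michael–Dieckmann, an anionic [4+2] annulation), closing the carbocycle in one operation. C2 is set by an asymmetric vinylogous aldol and C4 by Luche reduction; deallylative decarboxylation finishes the synthesis.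

Key step: step 4

Remark on numbering: atom labels follow the chromenone skeleton of the target (O1, C2, C3, C4, C4a, C5, C6, C7, C8, C8a). The target is (2S,4R), with the C2 heptadecyl and C4 hydroxyl cis.

Assumption: in step 1 the (R)-BINOL/Ti(OiPr)4 catalyst is taken to direct the dienolate to the Re face of the aldehyde, which corresponds to the (5S)-alcohol. If the opposite sense is found, (S)-BINOL is used and nothing else changes.

**Step 1**
Reactants: 1 octadecanal; 2 1-methoxy-1,3-bis(trimethylsilyloxy)buta-1,3-diene
Product: 4 methyl (5S)-5-hydroxy-3-oxodocosanoate, via bis-silylated aldol adduct 3 (not isolated)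
Conditions: Ti(OiPr)4 (10 mol %), (R)-BINOL (10 mol %), 4 Å MS, THF, −40 °C → rt; then TFA (cat.), THF–H2O, 0 °C
Reagents that add atoms: none
Why: Catalytic asymmetric vinylogous Mukaiyama aldol, in which the BINOL–titanium complex activates the aldehyde and the terminal CH2 of the diene should attack its Re face to set C5 as S (the future C2), after which acidic hydrolysis removes both silyl groups.

**Step 2**
Reactants: 4 methyl (5S)-5-hydroxy-3-oxodocosanoate; 5 N,N-dimethylacetamide dimethyl acetal
Product: 7 methyl (2S)-2-heptadecyl-6-methyl-4-oxo-3,4-dihydro-2H-pyran-5-carboxylate, via enaminone 6 (not isolated)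
Conditions: toluene, rt; then AcOH, 50 °C
Reagents that add atoms: none
Why: Amide-acetal condensation at the active methylene gives enaminone 6, and acid-promoted intramolecular addition–elimination of the δ-hydroxyl at the enamine carbon expels dimethylamine to close the dihydropyranone, leaving C2 untouched under these non-basic conditions.

**Step 3**
Reactants: 7 methyl (2S)-2-heptadecyl-6-methyl-4-oxo-3,4-dihydro-2H-pyran-5-carboxylate
Product: 8 methyl (2S,4R)-2-heptadecyl-4-hydroxy-6-methyl-3,4-dihydro-2H-pyran-5-carboxylate
Conditions: NaBH4, CeCl3·7H2O, MeOH–THF, −40 °C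
Reagents that add atoms: none
Why: Luche reduction should add hydride 1,2 to the C4 ketone rather than to the ester or the tetrasubstituted push–pull alkene, and axial delivery on the half-chair with the heptadecyl group pseudo-equatorial should place the new hydroxyl pseudo-equatorial, cis to C2 (4R).

**Step 4**
Reactants: 8 methyl (2S,4R)-2-heptadecyl-4-hydroxy-6-methyl-3,4-dihydro-2H-pyran-5-carboxylate; 9 allyl acrylate
Product: 12 allyl (2S,4R)-2-heptadecyl-4-hydroxy-5-oxo-3,4,5,6,7,8-hexahydro-2H-chromene-6-carboxylate (C6 epimer mixture), via alkoxide–dienolate dianion 10 (not isolated), via Michael adduct enolate 11 (not isolated)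
Conditions: LDA (2.1 equiv), THF, −78 °C; then 9 (1.1 equiv), −78 → 0 °C; AcOH quench
Reagents that add atoms: none
Why: Lithium diisopropylamide first forms the C4 lithium alkoxide and then removes a proton from the C8 methyl, the only carbon acid (γ to the C5 ester through C4a=C8a and cis to it), giving the chelated dianion 10; its unhindered C8 terminus adds 1,4 to allyl acrylate (C7–C8 bond), and the resulting ester enolate 11 attacks the C5 ester with loss of methoxide (C5–C6 bond). The closest known reaction type is the Michael–Dieckmann (Staunton–Weinreb-type, anionic [4+2]) annulation of γ-lithiated β-alkoxy enoates and ortho-toluates with acrylates. The carbocycle closes by a 6-(enolexo)-exo-trig acyl substitution, driven to completion by deprotonation of the new β-keto ester by the released methoxide. The only new stereocentre, C6, is epimerisable and is erased in step 5, so it needs no control. The step needs γ- over α-attack and C- over O-attack of the dienolate, secured by the fully substituted α-carbon C4a and the soft acceptor. It also needs the C4 oxygen to stay in place, secured by using the free alkoxide, which cannot leave by β-elimination as a protected oxygen could; C2 and C4 carry no acidic hydrogen.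

**Step 5**
Reactants: 12 allyl (2S,4R)-2-heptadecyl-4-hydroxy-5-oxo-3,4,5,6,7,8-hexahydro-2H-chromene-6-carboxylate
Product: 14 (2S,4R)-2-heptadecyl-4-hydroxy-2,3,4,6,7,8-hexahydro-5H-chromen-5-one, via β-keto acid 13 (not isolated)
Conditions: Pd(OAc)2 (5 mol %), PPh3 (20 mol %), HCO2H, Et3N, THF, rt → 40 °C
Reagents that add atoms: none
Why: Tsuji deallylation, in which zerovalent palladium ionises the allyl ester, formate reduces the π-allyl unit to propene (outpacing decarboxylative allylation), and the vinylogous β-keto acid 13 loses CO2 to give 14 in a buffered medium that should spare the 4-hydroxy vinylogous ester and both stereocentres.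

**Compound list**
1 | octadecanal | CCCCCCCCCCCCCCCCCC=O | starting material
2 | 1-methoxy-1,3-bis(trimethylsilyloxy)buta-1,3-diene | COC(O[Si](C)(C)C)=CC(=C)O[Si](C)(C)C | starting material
3 | methyl (5S)-3,5-bis(trimethylsilyloxy)docos-2-enoate (alkene geometry not defined) | CCCCCCCCCCCCCCCCC[C@H](O[Si](C)(C)C)CC(O[Si](C)(C)C)=CC(=O)OC | intermediate (not isolated)
4 | methyl (5S)-5-hydroxy-3-oxodocosanoate | CCCCCCCCCCCCCCCCC[C@H](O)CC(=O)CC(=O)OC | intermediate
5 | N,N-dimethylacetamide dimethyl acetal (1,1-dimethoxy-N,N-dimethylethanamine) | CC(OC)(OC)N(C)C | starting material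
6 | methyl (5S)-2-[1-(dimethylamino)ethylidene]-5-hydroxy-3-oxodocosanoate | CCCCCCCCCCCCCCCCC[C@H](O)CC(=O)C(C(=O)OC)=C(C)N(C)C | intermediate (not isolated)
7 | methyl (2S)-2-heptadecyl-6-methyl-4-oxo-3,4-dihydro-2H-pyran-5-carboxylate | CCCCCCCCCCCCCCCCC[C@H]1CC(=O)C(C(=O)OC)=C(C)O1 | intermediate
8 | methyl (2S,4R)-2-heptadecyl-4-hydroxy-6-methyl-3,4-dihydro-2H-pyran-5-carboxylate | CCCCCCCCCCCCCCCCC[C@H]1C[C@@H](O)C(C(=O)OC)=C(C)O1 | intermediate
9 | allyl acrylate (prop-2-en-1-yl prop-2-enoate) | C=CC(=O)OCC=C | starting material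
10 | dilithium alkoxide–dienolate of 8 (C4 lithium alkoxide, lithium ketene acetal at C5, exocyclic C8 methylidene) | CCCCCCCCCCCCCCCCC[C@H]1C[C@@H](O[Li])C(=C(OC)O[Li])C(=C)O1 | intermediate (not isolated)
11 | dilithium Michael adduct (C4 lithium alkoxide, lithium enolate of the allyl ester on the new C8–C7–C6 chain) | CCCCCCCCCCCCCCCCC[C@H]1C[C@@H](O[Li])C(C(=O)OC)=C(CCC=C(O[Li])OCC=C)O1 | intermediate (not isolated)
12 | allyl (2S,4R)-2-heptadecyl-4-hydroxy-5-oxo-3,4,5,6,7,8-hexahydro-2H-chromene-6-carboxylate (C6 epimer mixture) | CCCCCCCCCCCCCCCCC[C@H]1C[C@@H](O)C2=C(CCC(C(=O)OCC=C)C2=O)O1 | intermediate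
13 | (2S,4R)-2-heptadecyl-4-hydroxy-5-oxo-3,4,5,6,7,8-hexahydro-2H-chromene-6-carboxylic acid | CCCCCCCCCCCCCCCCC[C@H]1C[C@@H](O)C2=C(CCC(C(=O)O)C2=O)O1 | intermediate (not isolated)
14 | (2S,4R)-2-heptadecyl-4-hydroxy-2,3,4,6,7,8-hexahydro-5H-chromen-5-one | CCCCCCCCCCCCCCCCC[C@H]1C[C@@H](O)C2=C(CCCC2=O)O1 | target

**Totals**
Total step count: 5. Longest linear sequence: 5 steps (from octadecanal 1).

**Steps most likely to fail**

Step 4 (key annulation). The dienolate may react through C4a or oxygen, anionic oligomerisation of the acrylate may outpace ring closure, or the sequence may stall after the Michael addition because the C5 ester is a deactivated vinylogous carbonate. Fallback: from 8 the same two bonds are made by a Diels–Alder reaction. LDA (2.2 equiv) and Me3SiCl (2.5 equiv) in THF at −78 °C should convert 8 into the bis-silylated exocyclic diene (2S,4R)-2-heptadecyl-5-[methoxy(trimethylsilyloxy)methylidene]-6-methylidene-4-(trimethylsilyloxy)oxane F1. Cycloaddition with phenyl vinyl sulfone (toluene, 80 °C), in which the nucleophilic C8 terminus should bond to the sulfone β-carbon, followed by mild hydrolysis (aqueous citric acid, THF), should give (2S,4R)-2-heptadecyl-4-hydroxy-6-(phenylsulfonyl)-2,3,4,6,7,8-hexahydro-5H-chromen-5-one F2. Reductive desulfonylation with aluminium amalgam (Al/Hg, THF–H2O, 0 °C) rejoins the route at the target 14.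

Step 1 (asymmetric vinylogous aldol). Facial discrimination by the catalyst may be poor, or of the opposite sense, with a long unbranched aliphatic aldehyde. Fallback: from 1, Roskamp homologation (ethyl diazoacetate, SnCl2 cat., CH2Cl2, rt) should give ethyl 3-oxoicosanoate F3. Noyori hydrogenation (H2, RuCl2[(S)-BINAP], EtOH, 50 °C), whose sense for β-keto esters is secure, should give ethyl (3S)-3-hydroxyicosanoate F4. Cross-Claisen condensation with excess lithium enolate of methyl acetate (LDA, MeOAc, THF, −78 → −20 °C) rejoins the route at 4.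

Step 3 (Luche reduction). Facial selectivity of hydride delivery may be poor, because the neighbouring ester could erode the usual axial preference and leave much of the material as the C4 epimer. Fallback: from 7 the reduction is run as before and the epimer methyl (2S,4S)-2-heptadecyl-4-hydroxy-6-methyl-3,4-dihydro-2H-pyran-5-carboxylate F5 is separated. Mitsunobu inversion (4-nitrobenzoic acid, PPh3, DIAD, THF, 0 °C) should give methyl (2S,4R)-2-heptadecyl-6-methyl-4-[(4-nitrobenzoyl)oxy]-3,4-dihydro-2H-pyran-5-carboxylate F6. Methanolysis (K2CO3, MeOH, 0 °C) rejoins the route at 8, so that both epimers converge.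

**Further compounds**
F1 | step 4 | (2S,4R)-2-heptadecyl-5-[methoxy(trimethylsilyloxy)methylidene]-6-methylidene-4-(trimethylsilyloxy)oxane | CCCCCCCCCCCCCCCCC[C@H]1C[C@@H](O[Si](C)(C)C)C(=C(OC)O[Si](C)(C)C)C(=C)O1
F2 | step 4 | (2S,4R)-2-heptadecyl-4-hydroxy-6-(phenylsulfonyl)-2,3,4,6,7,8-hexahydro-5H-chromen-5-one | CCCCCCCCCCCCCCCCC[C@H]1C[C@@H](O)C2=C(CCC(S(=O)(=O)c3ccccc3)C2=O)O1
F3 | step 1 | ethyl 3-oxoicosanoate | CCCCCCCCCCCCCCCCCC(=O)CC(=O)OCC
F4 | step 1 | ethyl (3S)-3-hydroxyicosanoate | CCCCCCCCCCCCCCCCC[C@H](O)CC(=O)OCC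
F5 | step 3 | methyl (2S,4S)-2-heptadecyl-4-hydroxy-6-methyl-3,4-dihydro-2H-pyran-5-carboxylate | CCCCCCCCCCCCCCCCC[C@H]1C[C@H](O)C(C(=O)OC)=C(C)O1
F6 | step 3 | methyl (2S,4R)-2-heptadecyl-6-methyl-4-[(4-nitrobenzoyl)oxy]-3,4-dihydro-2H-pyran-5-carboxylate | CCCCCCCCCCCCCCCCC[C@H]1C[C@@H](OC(=O)c2ccc(cc2)[N+](=O)[O-])C(C(=O)OC)=C(C)O1
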